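**Retrosynthetic overview**
1. Numbering: C1 is the carboxyl carbon and C17 is the CH bound to C4 of the oxazole. The enabling feature is that C8 is an unsubstituted CH2 between the syn-related carbinols C7 and C9, and the C11 oxygen stands 1,5-anti to the C7 oxygen. C7–C8 is therefore the aldol bond of a C9 methyl ketone that carries its own directing oxygen at C11.
2. Key disconnection C7–C8: a one-flask enolboration, 1,5-anti boron aldol and LiBH4 chelate reduction joins the C8–C17 oxazolyl-triene methyl ketone to the C1–C7 dienyl aldehyde and sets C7 and C9. C11–O is a fluoride-labile (triisopropylsiloxy)methyl (TOM) ether, and C1 is held at the silyl-ether (alcohol) level so that C6–H is not acidified through the diene by an ester.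
3. Ketone half: C8–C9 by MeMgBr on a Weinreb amide, C10–C11 by Evans syn aldol, C14=C15 by vinylogous HWE, C16=C17 by Wittig olefination of 2-methyloxazole-4-carbaldehyde.
4. Aldehyde half: C6 comes from the (R)-Roche ester and C4=C5 from the same vinylogous HWE reagent, because both halves hold the same 2-methylpenta-2,4-dienyl unit (C1–C5 and C11–C15).
5. Rings: the 2-methyl-1,3-oxazole is bought and no ring of the target has to be formed. The only ring made is the temporary six-membered O–B–O chelate of the key step. End game: fluoride, then C1 alcohol to aldehyde to acid.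

Key step: step 18

Assumption: the TOM ether oxygen at C11, an unhindered acetal-type alkyl ether oxygen, is taken to direct the boron aldol 1,5-anti as 4-methoxybenzyl (PMB) ethers and benzylidene acetals do. All polyenes are handled with exclusion of light.

**Step 1**
Reactants: 1 ethyl (E)-2-methylbut-2-enoate (ethyl tiglate)
Product: 2 ethyl (E)-4-bromo-2-methylbut-2-enoate
Conditions: NBS, AIBN (cat.), PhCF3, reflux
Reagents that add atoms: N-bromosuccinimide, O=C1CCC(=O)N1Br
Why: Wohl–Ziegler allylic bromination, in which the allyl radical of the tiglate should be brominated mainly at the terminal C4 methyl group with the conjugated E ester retained, the isomeric 2-(bromomethyl) ester being removable by distillation.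

**Step 2**
Reactants: 2 ethyl (E)-4-bromo-2-methylbut-2-enoate
Product: 3 ethyl (E)-4-(diethoxyphosphoryl)-2-methylbut-2-enoate
Conditions: P(OEt)3, neat, 130 °C
Reagents that add atoms: triethyl phosphite, CCOP(OCC)OCC
Why: Michaelis–Arbuzov reaction of a primary allylic bromide, driven by loss of volatile bromoethane.

**Step 3**
Reactants: 4 methyl (R)-3-hydroxy-2-methylpropanoate ((R)-Roche ester)
Product: 5 methyl (R)-2-methyl-3-[(triethylsilyl)oxy]propanoate
Conditions: TESCl, imidazole, CH2Cl2, 0 °C to rt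
Reagents that add atoms: chlorotriethylsilane, CC[Si](Cl)(CC)CC
Why: Standard silylation of a primary alcohol, the TES group being chosen because it can later be removed beside a TBS ether.

**Step 4**
Reactants: 5 methyl (R)-2-methyl-3-[(triethylsilyl)oxy]propanoate
Product: 6 (R)-2-methyl-3-[(triethylsilyl)oxy]propanal
Conditions: i-Bu2AlH (1 equiv), CH2Cl2, −78 °C
Reagents that add atoms: none
Why: Partial ester reduction through the aluminium hemiacetal that is stable at −78 °C, which leaves the α-stereocentre (later C6) untouched.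

**Step 5**
Reactants: 6 (R)-2-methyl-3-[(triethylsilyl)oxy]propanal; 3 ethyl (E)-4-(diethoxyphosphoryl)-2-methylbut-2-enoate
Product: 7 ethyl (2E,4E,6S)-2,6-dimethyl-7-[(triethylsilyl)oxy]hepta-2,4-dienoate
Conditions: 3, LiN(SiMe3)2, THF, −78 °C; then 6, −78 to 0 °C
Reagents that add atoms: none
Why: Vinylogous Horner–Wadsworth–Emmons olefination, in which the stabilised anion reacts at the carbon next to phosphorus and should give the new C4=C5 bond E, while the low temperature protects the α-stereocentre of 6.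

**Step 6**
Reactants: 7 ethyl (2E,4E,6S)-2,6-dimethyl-7-[(triethylsilyl)oxy]hepta-2,4-dienoate
Product: 8 (2E,4E,6S)-2,6-dimethyl-7-[(triethylsilyl)oxy]hepta-2,4-dien-1-ol
Conditions: i-Bu2AlH (2.5 equiv), CH2Cl2, −78 °C
Reagents that add atoms: none
Why: Clean 1,2-reduction of a conjugated ester by i-Bu2AlH, which takes the electron-withdrawing group off the diene before C7 is raised to the aldehyde level.

**Step 7**
Reactants: 8 (2E,4E,6S)-2,6-dimethyl-7-[(triethylsilyl)oxy]hepta-2,4-dien-1-ol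
Product: 9 (2E,4E,6S)-1-[(tert-butyldimethylsilyl)oxy]-2,6-dimethyl-7-[(triethylsilyl)oxy]hepta-2,4-diene
Conditions: TBSCl, imidazole, CH2Cl2, 0 °C to rt
Reagents that add atoms: tert-butylchlorodimethylsilane, CC(C)(C)[Si](C)(C)Cl
Why: Standard silylation of the primary allylic alcohol under conditions that leave the TES ether intact.

**Step 8**
Reactants: 9 (2E,4E,6S)-1-[(tert-butyldimethylsilyl)oxy]-2,6-dimethyl-7-[(triethylsilyl)oxy]hepta-2,4-diene
Product: 10 (2S,3E,5E)-7-[(tert-butyldimethylsilyl)oxy]-2,6-dimethylhepta-3,5-dien-1-ol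
Conditions: PPTS (cat.), MeOH/CH2Cl2, 0 °C
Reagents that add atoms: none
Why: Acid-catalysed methanolysis distinguishes silyl ethers by the bulk at silicon, so the primary TES ether should be cleaved well before the primary TBS ether.

**Step 9**
Reactants: 10 (2S,3E,5E)-7-[(tert-butyldimethylsilyl)oxy]-2,6-dimethylhepta-3,5-dien-1-ol
Product: 11 (2S,3E,5E)-7-[(tert-butyldimethylsilyl)oxy]-2,6-dimethylhepta-3,5-dienal
Conditions: Dess–Martin periodinane, NaHCO3, CH2Cl2, 0 °C; used crude at once in step 18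
Reagents that add atoms: none
Why: Dess–Martin oxidation runs without amine base and is buffered here, so the β,γ-unsaturated aldehyde should form without loss of the C6 configuration or migration of the C4=C5 bond.

**Step 10**
Reactants: 12 2-methyl-1,3-oxazole-4-carbaldehyde; 13 2-(triphenylphosphoranylidene)propanal
Product: 14 (E)-2-methyl-3-(2-methyl-1,3-oxazol-4-yl)prop-2-enal
Conditions: toluene, 90 °C
Reagents that add atoms: none
Why: Wittig olefination with a stabilised ylide should give the E trisubstituted C16=C17 bond, and the hindered, less electrophilic enal product reacts on only slowly.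

**Step 11**
Reactants: 14 (E)-2-methyl-3-(2-methyl-1,3-oxazol-4-yl)prop-2-enal; 3 ethyl (E)-4-(diethoxyphosphoryl)-2-methylbut-2-enoate
Product: 15 ethyl (2E,4E,6E)-2,6-dimethyl-7-(2-methyl-1,3-oxazol-4-yl)hepta-2,4,6-trienoate
Conditions: 3, LiN(SiMe3)2, THF, −78 °C; then 14, −78 to 0 °C
Reagents that add atoms: none
Why: The same vinylogous Horner–Wadsworth–Emmons olefination as in step 5 should form C14=C15 with E geometry on a non-enolisable enal.

**Step 12**
Reactants: 15 ethyl (2E,4E,6E)-2,6-dimethyl-7-(2-methyl-1,3-oxazol-4-yl)hepta-2,4,6-trienoate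
Product: 16 (2E,4E,6E)-2,6-dimethyl-7-(2-methyl-1,3-oxazol-4-yl)hepta-2,4,6-trien-1-ol
Conditions: i-Bu2AlH (2.5 equiv), CH2Cl2, −78 °C
Reagents that add atoms: none
Why: 1,2-Reduction of the conjugated ester by i-Bu2AlH, to which the oxazole and the triene are inert at −78 °C.

**Step 13**
Reactants: 16 (2E,4E,6E)-2,6-dimethyl-7-(2-methyl-1,3-oxazol-4-yl)hepta-2,4,6-trien-1-ol
Product: 17 (2E,4E,6E)-2,6-dimethyl-7-(2-methyl-1,3-oxazol-4-yl)hepta-2,4,6-trienal
Conditions: MnO2, CH2Cl2, rt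
Reagents that add atoms: none
Why: Selective allylic alcohol oxidation with MnO2 under neutral conditions that keep the olefin geometry.

**Step 14**
Reactants: 17 (2E,4E,6E)-2,6-dimethyl-7-(2-methyl-1,3-oxazol-4-yl)hepta-2,4,6-trienal; 18 (R)-4-benzyl-3-propanoyl-1,3-oxazolidin-2-one
Product: 20 (R)-4-benzyl-3-[(2R,3R,4E,6E,8E)-3-hydroxy-2,4,8-trimethyl-9-(2-methyl-1,3-oxazol-4-yl)nona-4,6,8-trienoyl]-1,3-oxazolidin-2-one, via Z-enol dibutylborinate 19 (not isolated)
Conditions: 18, n-Bu2BOTf, Et3N, CH2Cl2, −78 to 0 °C; 17, −78 to 0 °C; then pH 7 buffer, MeOH, 30% H2O2, 0 °C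
Reagents that add atoms: none
Why: Evans syn aldol, in which 19 reacts through a chair Zimmerman–Traxler transition state on the enolate face away from the benzyl group of the (R)-auxiliary, which should set C10 and C11 as the (2R,3R) syn pair.

**Step 15**
Reactants: 20 syn aldol adduct
Product: 21 (2R,3R,4E,6E,8E)-3-hydroxy-N-methoxy-N,2,4,8-tetramethyl-9-(2-methyl-1,3-oxazol-4-yl)nona-4,6,8-trienamide
Conditions: MeNHOMe·HCl, AlMe3, THF, −10 to 0 °C
Reagents that add atoms: N,O-dimethylhydroxylamine hydrochloride, CNOC.Cl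
Why: Aluminium-amide transamidation to the Weinreb amide, assisted by the free β-hydroxyl group, attacks the exocyclic carbonyl group and does not epimerise C10.

**Step 16**
Reactants: 21 β-hydroxy Weinreb amide
Product: 22 (2R,3R,4E,6E,8E)-N-methoxy-N,2,4,8-tetramethyl-9-(2-methyl-1,3-oxazol-4-yl)-3-{[(triisopropylsilyl)oxy]methoxy}nona-4,6,8-trienamide
Conditions: TOMCl, i-Pr2NEt, Bu4NI (cat.), CH2Cl2, rt to 40 °C
Reagents that add atoms: (triisopropylsiloxy)methyl chloride, ClCO[Si](C(C)C)(C(C)C)C(C)C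
Why: O-alkylation with an α-chloro ether under amine base (as with MOM, SEM or BOM chloride) avoids the acid that would ionise the trienylic carbinol and the strong base that would cause retro-aldol cleavage, and it leaves at C11 an alkyl-type ether oxygen that fluoride can remove.

**Step 17**
Reactants: 22 TOM-protected Weinreb amide
Product: 23 (3R,4R,5E,7E,9E)-3,5,9-trimethyl-10-(2-methyl-1,3-oxazol-4-yl)-4-{[(triisopropylsilyl)oxy]methoxy}deca-5,7,9-trien-2-one
Conditions: MeMgBr, THF, −78 to 0 °C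
Reagents that add atoms: methylmagnesium bromide, C[Mg]Br
Why: Weinreb ketone synthesis, in which the stable magnesium chelate stops the addition at the ketone stage and brings in C8.

**Step 18**
Reactants: 23 C8–C17 methyl ketone; 11 C1–C7 aldehyde
Product: 26 (2E,4E,6S,7R,9S,10S,11R,12E,14E,16E)-1-[(tert-butyldimethylsilyl)oxy]-2,6,10,12,16-pentamethyl-17-(2-methyl-1,3-oxazol-4-yl)-11-{[(triisopropylsilyl)oxy]methoxy}heptadeca-2,4,12,14,16-pentaene-7,9-diol, via enol dicyclohexylborinate 24 (not isolated), via chelated boron aldolate 25 (not isolated)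
Conditions: 23, (c-C6H11)2BCl, Et3N, Et2O, 0 °C; 11, −78 °C; LiBH4 (THF), −78 °C; then MeOH, pH 7 buffer, 30% H2O2, 0 °C
Reagents that add atoms: none
Why: (c-C6H11)2BCl/Et3N enolises 23 only at the unhindered C8 methyl group to give 24, which binds aldehyde 11 at boron and forms the C7–C8 bond through a cyclic boat-like transition state to give aldolate 25, and LiBH4 then reduces the boron-chelated C9 ketone in the same flask before H2O2 releases the diol. The closest known reaction types are the 1,5-anti boron aldol of β-alkoxy methyl ketones and the one-pot boron aldol/LiBH4 syn reduction (the in situ form of a Narasaka–Prasad reduction). No ring of the target is closed; the only ring is the temporary six-membered chelate C7–O–B···O=C9–C8 of 25, closed by O-to-B coordination and destroyed in the work-up. C7 (R) is controlled by the C11 stereocentre: in the favoured transition state the formyl C–H of 11 is hydrogen-bonded to the C11 ether oxygen and the triene-bearing substituent points away from the boron ligands, which places C7–O anti to C11–O. C9 (S) is controlled by C7: hydride attacks the half-chair chelate, with the C7 side chain equatorial, from the axial direction, which gives the 7,9-syn diol (also 9,11-anti). The step needs enolate control to override the weak Felkin–Anh bias of 11 (its methyl and alkenyl groups differ little in size), no enolisation of 11 (no conjugated ester at C1, less amine than boron reagent, −78 °C) and chemoselective hydride delivery (the chelated ketone is the only activated carbonyl group).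

**Step 19**
Reactants: 26 protected 7,9-diol
Product: 27 (2E,4E,6S,7R,9S,10S,11R,12E,14E,16E)-2,6,10,12,16-pentamethyl-17-(2-methyl-1,3-oxazol-4-yl)heptadeca-2,4,12,14,16-pentaene-1,7,9,11-tetrol
Conditions: Bu4NF, THF, 0 °C to rt
Reagents that add atoms: none
Why: Fluoride desilylation, in which loss of the TIPS group leaves a formaldehyde hemiacetal that collapses to the free C11 alcohol while the primary TBS ether is cleaved at the same time, with no acid or oxidant near the triene.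

**Step 20**
Reactants: 27 tetrol
Product: 28 (2E,4E,6S,7R,9S,10S,11R,12E,14E,16E)-7,9,11-trihydroxy-2,6,10,12,16-pentamethyl-17-(2-methyl-1,3-oxazol-4-yl)heptadeca-2,4,12,14,16-pentaenal
Conditions: TEMPO (cat.), PhI(OAc)2, CH2Cl2, 0 °C to rt
Reagents that add atoms: none
Why: Oxoammonium (TEMPO) oxidation strongly prefers unhindered primary alcohols, so the dienylic C1 alcohol should be oxidised ahead of the hindered secondary carbinols at C7, C9 and C11 and should stop at the conjugated aldehyde.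

**Step 21**
Reactants: 28 trihydroxy dienal
Product: 29 (2E,4E,6S,7R,9S,10S,11R,12E,14E,16E)-7,9,11-trihydroxy-2,6,10,12,16-pentamethyl-17-(2-methyl-1,3-oxazol-4-yl)heptadeca-2,4,12,14,16-pentaenoic acid (target)
Conditions: NaClO2, NaH2PO4, 2-methyl-2-butene, t-BuOH/H2O, 0 °C to rt
Reagents that add atoms: sodium chlorite, [Na+].[O-]Cl=O
Why: Pinnick oxidation converts only the aldehyde into the acid at mildly acidic pH, and the excess 2-methyl-2-butene traps hypochlorous acid before it can reach the polyenes.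

**Compound list**
1 | ethyl (E)-2-methylbut-2-enoate (ethyl tiglate) | C/C=C(\C)C(=O)OCC | starting material
2 | ethyl (E)-4-bromo-2-methylbut-2-enoate | BrC/C=C(\C)C(=O)OCC | intermediate
3 | ethyl (E)-4-(diethoxyphosphoryl)-2-methylbut-2-enoate | CCOC(=O)/C(C)=C/CP(=O)(OCC)OCC | intermediate
4 | methyl (R)-3-hydroxy-2-methylpropanoate | OC[C@@H](C)C(=O)OC | starting material
5 | methyl (R)-2-methyl-3-[(triethylsilyl)oxy]propanoate | CC[Si](CC)(CC)OC[C@@H](C)C(=O)OC | intermediate
6 | (R)-2-methyl-3-[(triethylsilyl)oxy]propanal | CC[Si](CC)(CC)OC[C@@H](C)C=O | intermediate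
7 | ethyl (2E,4E,6S)-2,6-dimethyl-7-[(triethylsilyl)oxy]hepta-2,4-dienoate | CC[Si](CC)(CC)OC[C@@H](C)/C=C/C=C(\C)C(=O)OCC | intermediate
8 | (2E,4E,6S)-2,6-dimethyl-7-[(triethylsilyl)oxy]hepta-2,4-dien-1-ol | CC[Si](CC)(CC)OC[C@@H](C)/C=C/C=C(\C)CO | intermediate
9 | (2E,4E,6S)-1-[(tert-butyldimethylsilyl)oxy]-2,6-dimethyl-7-[(triethylsilyl)oxy]hepta-2,4-diene | CC[Si](CC)(CC)OC[C@@H](C)/C=C/C=C(\C)CO[Si](C)(C)C(C)(C)C | intermediate
10 | (2S,3E,5E)-7-[(tert-butyldimethylsilyl)oxy]-2,6-dimethylhepta-3,5-dien-1-ol | OC[C@@H](C)/C=C/C=C(\C)CO[Si](C)(C)C(C)(C)C | intermediate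
11 | (2S,3E,5E)-7-[(tert-butyldimethylsilyl)oxy]-2,6-dimethylhepta-3,5-dienal | O=C[C@@H](C)/C=C/C=C(\C)CO[Si](C)(C)C(C)(C)C | intermediate
12 | 2-methyl-1,3-oxazole-4-carbaldehyde | Cc1nc(C=O)co1 | starting material
13 | 2-(triphenylphosphoranylidene)propanal | CC(C=O)=P(c1ccccc1)(c1ccccc1)c1ccccc1 | starting material
14 | (E)-2-methyl-3-(2-methyl-1,3-oxazol-4-yl)prop-2-enal | O=C/C(C)=C/c1coc(C)n1 | intermediate
15 | ethyl (2E,4E,6E)-2,6-dimethyl-7-(2-methyl-1,3-oxazol-4-yl)hepta-2,4,6-trienoate | CCOC(=O)/C(C)=C/C=C/C(C)=C/c1coc(C)n1 | intermediate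
16 | (2E,4E,6E)-2,6-dimethyl-7-(2-methyl-1,3-oxazol-4-yl)hepta-2,4,6-trien-1-ol | OC/C(C)=C/C=C/C(C)=C/c1coc(C)n1 | intermediate
17 | (2E,4E,6E)-2,6-dimethyl-7-(2-methyl-1,3-oxazol-4-yl)hepta-2,4,6-trienal | O=C/C(C)=C/C=C/C(C)=C/c1coc(C)n1 | intermediate
18 | (R)-4-benzyl-3-propanoyl-1,3-oxazolidin-2-one | CCC(=O)N1C(=O)OC[C@H]1Cc1ccccc1 | starting material
19 | Z-enol dibutylborinate of 18 (not isolated) | C/C=C(\OB(CCCC)CCCC)N1C(=O)OC[C@H]1Cc1ccccc1 | intermediate
20 | (R)-4-benzyl-3-[(2R,3R,4E,6E,8E)-3-hydroxy-2,4,8-trimethyl-9-(2-methyl-1,3-oxazol-4-yl)nona-4,6,8-trienoyl]-1,3-oxazolidin-2-one | CC(/C=C/C=C(\C)[C@H](O)[C@@H](C)C(=O)N1C(=O)OC[C@H]1Cc1ccccc1)=C\c1coc(C)n1 | intermediate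
21 | (2R,3R,4E,6E,8E)-3-hydroxy-N-methoxy-N,2,4,8-tetramethyl-9-(2-methyl-1,3-oxazol-4-yl)nona-4,6,8-trienamide | CC(/C=C/C=C(\C)[C@H](O)[C@@H](C)C(=O)N(C)OC)=C\c1coc(C)n1 | intermediate
22 | TOM ether of 21 | CC(/C=C/C=C(\C)[C@H](OCO[Si](C(C)C)(C(C)C)C(C)C)[C@@H](C)C(=O)N(C)OC)=C\c1coc(C)n1 | intermediate
23 | (3R,4R,5E,7E,9E)-3,5,9-trimethyl-10-(2-methyl-1,3-oxazol-4-yl)-4-{[(triisopropylsilyl)oxy]methoxy}deca-5,7,9-trien-2-one | CC(/C=C/C=C(\C)[C@H](OCO[Si](C(C)C)(C(C)C)C(C)C)[C@@H](C)C(C)=O)=C\c1coc(C)n1 | intermediate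
24 | enol dicyclohexylborinate of 23 at C8=C9 (not isolated) | CC(/C=C/C=C(\C)[C@H](OCO[Si](C(C)C)(C(C)C)C(C)C)[C@@H](C)C(=C)OB(C1CCCCC1)C1CCCCC1)=C\c1coc(C)n1 | intermediate
25 | dicyclohexylboron aldolate, (7R)-C7–O–B with the C9 ketone coordinated (not isolated) | CC(/C=C/C=C(\C)[C@H](OCO[Si](C(C)C)(C(C)C)C(C)C)[C@@H](C)C(=O)C[C@@H](OB(C1CCCCC1)C1CCCCC1)[C@@H](C)/C=C/C=C(\C)CO[Si](C)(C)C(C)(C)C)=C\c1coc(C)n1 | intermediate
26 | C1-OTBS, C11-OTOM (6S,7R,9S,10S,11R)-7,9-diol (full name in step 18) | CC(/C=C/C=C(\C)[C@H](OCO[Si](C(C)C)(C(C)C)C(C)C)[C@@H](C)[C@@H](O)C[C@@H](O)[C@@H](C)/C=C/C=C(\C)CO[Si](C)(C)C(C)(C)C)=C\c1coc(C)n1 | intermediate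
27 | (2E,4E,6S,7R,9S,10S,11R,12E,14E,16E)-2,6,10,12,16-pentamethyl-17-(2-methyl-1,3-oxazol-4-yl)heptadeca-2,4,12,14,16-pentaene-1,7,9,11-tetrol | CC(/C=C/C=C(\C)[C@H](O)[C@@H](C)[C@@H](O)C[C@@H](O)[C@@H](C)/C=C/C=C(\C)CO)=C\c1coc(C)n1 | intermediate
28 | (2E,4E,6S,7R,9S,10S,11R,12E,14E,16E)-7,9,11-trihydroxy-2,6,10,12,16-pentamethyl-17-(2-methyl-1,3-oxazol-4-yl)heptadeca-2,4,12,14,16-pentaenal | CC(/C=C/C=C(\C)[C@H](O)[C@@H](C)[C@@H](O)C[C@@H](O)[C@@H](C)/C=C/C=C(\C)C=O)=C\c1coc(C)n1 | intermediate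
29 | (2E,4E,6S,7R,9S,10S,11R,12E,14E,16E)-7,9,11-trihydroxy-2,6,10,12,16-pentamethyl-17-(2-methyl-1,3-oxazol-4-yl)heptadeca-2,4,12,14,16-pentaenoic acid | CC(/C=C/C=C(\C)[C@H](O)[C@@H](C)[C@@H](O)C[C@@H](O)[C@@H](C)/C=C/C=C(\C)C(=O)O)=C\c1coc(C)n1 | target

**Step count:** 21 steps in total. The longest linear sequence is 13 steps (steps 1, 2 and 11 to 21).

**Steps most likely to fail**

1. Step 18. The facial selectivity at C7 may be too low. The 1,5-anti preference of the enolate has to override the Felkin–Anh bias of the aldehyde (the target needs the 6,7-anti, anti-Felkin relation), and the TOM oxygen may direct less strongly than a benzyl-type ether. The fallback sets out from 21 and comes back at 27, and it exchanges the directing group for the one with the closest precedent.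
   - Compound 21 is treated with 4-methoxybenzyl 2,2,2-trichloroacetimidate and catalytic Sc(OTf)3 in toluene at 0 °C to give the C11 PMB ether Weinreb amide F1.
   - MeMgBr converts it into the PMB-protected methyl ketone F2.
   - The boron aldol/LiBH4 sequence with 11 gives the PMB-protected 7,9-diol F3.
   - DDQ in CH2Cl2/pH 7 buffer at 0 °C frees C11–OH to give the C1-TBS 7,9,11-triol F4, and Bu4NF then leads to 27.

2. Step 9. The C6 configuration may be lost by enolisation, and the C4=C5 bond may migrate into conjugation with the aldehyde, during oxidation or handling. The fallback sets out from 23 and comes back at 29. It postpones the diene, so that the aldol partner is a saturated aldehyde.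
   - Commercial methyl (S)-3-hydroxy-2-methylpropanoate is silylated (TESCl, imidazole) to methyl (S)-2-methyl-3-[(triethylsilyl)oxy]propanoate F5.
   - Reduction (i-Bu2AlH, −78 °C) gives (S)-2-methyl-3-[(triethylsilyl)oxy]propanal F6, in which CHO is C7 and CH2O is C5.
   - The aldol–reduction of step 18 with 23 gives the C5–C17 7,9-diol F7.
   - TBSOTf/2,6-lutidine gives the 7,9-bis-TBS ether F8, and PPTS in MeOH frees the primary C5 alcohol F9.
   - Dess–Martin oxidation gives the C5 aldehyde F10, an ordinary α-methyl-β-silyloxy aldehyde.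
   - HWE olefination with 3 and LiN(SiMe3)2 gives the fully protected ethyl dienoate F11.
   - Bu4NF removes both TBS groups and the TOM group to give the triol ethyl ester F12, and LiOH in THF/MeOH/H2O gives 29.

3. Step 20. Chemoselectivity may be lost through competing oxidation of the trienylic C11 carbinol. The fallback sets out from 26 and comes back at 29, and it moves the oxidation in front of the C11 deprotection.
   - PPTS in MeOH at rt removes only the primary allylic TBS ether of 26 to give the C11-TOM 1,7,9-triol F13.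
   - MnO2, which then finds a single allylic alcohol, gives the C11-TOM dienal F14.
   - Pinnick oxidation gives the C11-TOM acid F15, and Bu4NF gives 29.

**Further compounds**
F1 | step 18 | (2R,3R,4E,6E,8E)-N-methoxy-3-[(4-methoxybenzyl)oxy]-N,2,4,8-tetramethyl-9-(2-methyl-1,3-oxazol-4-yl)nona-4,6,8-trienamide | CC(/C=C/C=C(\C)[C@H](OCc1ccc(OC)cc1)[C@@H](C)C(=O)N(C)OC)=C\c1coc(C)n1
F2 | step 18 | (3R,4R,5E,7E,9E)-4-[(4-methoxybenzyl)oxy]-3,5,9-trimethyl-10-(2-methyl-1,3-oxazol-4-yl)deca-5,7,9-trien-2-one | CC(/C=C/C=C(\C)[C@H](OCc1ccc(OC)cc1)[C@@H](C)C(C)=O)=C\c1coc(C)n1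
F3 | step 18 | C1-OTBS, C11-OPMB (6S,7R,9S,10S,11R)-7,9-diol | CC(/C=C/C=C(\C)[C@H](OCc1ccc(OC)cc1)[C@@H](C)[C@@H](O)C[C@@H](O)[C@@H](C)/C=C/C=C(\C)CO[Si](C)(C)C(C)(C)C)=C\c1coc(C)n1
F4 | step 18 | C1-OTBS (6S,7R,9S,10S,11R)-7,9,11-triol | CC(/C=C/C=C(\C)[C@H](O)[C@@H](C)[C@@H](O)C[C@@H](O)[C@@H](C)/C=C/C=C(\C)CO[Si](C)(C)C(C)(C)C)=C\c1coc(C)n1
F5 | step 9 | methyl (S)-2-methyl-3-[(triethylsilyl)oxy]propanoate | CC[Si](CC)(CC)OC[C@H](C)C(=O)OC
F6 | step 9 | (S)-2-methyl-3-[(triethylsilyl)oxy]propanal | CC[Si](CC)(CC)OC[C@H](C)C=O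
F7 | step 9 | C5-OTES, C11-OTOM C5–C17 7,9-diol | CC(/C=C/C=C(\C)[C@H](OCO[Si](C(C)C)(C(C)C)C(C)C)[C@@H](C)[C@@H](O)C[C@@H](O)[C@@H](C)CO[Si](CC)(CC)CC)=C\c1coc(C)n1
F8 | step 9 | 7,9-bis-TBS ether of F7 | CC(/C=C/C=C(\C)[C@H](OCO[Si](C(C)C)(C(C)C)C(C)C)[C@@H](C)[C@@H](O[Si](C)(C)C(C)(C)C)C[C@@H](O[Si](C)(C)C(C)(C)C)[C@@H](C)CO[Si](CC)(CC)CC)=C\c1coc(C)n1
F9 | step 9 | primary C5 alcohol (7,9-bis-TBS, C11-OTOM) | CC(/C=C/C=C(\C)[C@H](OCO[Si](C(C)C)(C(C)C)C(C)C)[C@@H](C)[C@@H](O[Si](C)(C)C(C)(C)C)C[C@@H](O[Si](C)(C)C(C)(C)C)[C@@H](C)CO)=C\c1coc(C)n1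
F10 | step 9 | C5 aldehyde (7,9-bis-TBS, C11-OTOM) | CC(/C=C/C=C(\C)[C@H](OCO[Si](C(C)C)(C(C)C)C(C)C)[C@@H](C)[C@@H](O[Si](C)(C)C(C)(C)C)C[C@@H](O[Si](C)(C)C(C)(C)C)[C@@H](C)C=O)=C\c1coc(C)n1
F11 | step 9 | ethyl (2E,4E)-dienoate (7,9-bis-TBS, C11-OTOM) | CC(/C=C/C=C(\C)[C@H](OCO[Si](C(C)C)(C(C)C)C(C)C)[C@@H](C)[C@@H](O[Si](C)(C)C(C)(C)C)C[C@@H](O[Si](C)(C)C(C)(C)C)[C@@H](C)/C=C/C=C(\C)C(=O)OCC)=C\c1coc(C)n1
F12 | step 9 | ethyl ester of 29 | CC(/C=C/C=C(\C)[C@H](O)[C@@H](C)[C@@H](O)C[C@@H](O)[C@@H](C)/C=C/C=C(\C)C(=O)OCC)=C\c1coc(C)n1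
F13 | step 20 | C11-OTOM 1,7,9-triol | CC(/C=C/C=C(\C)[C@H](OCO[Si](C(C)C)(C(C)C)C(C)C)[C@@H](C)[C@@H](O)C[C@@H](O)[C@@H](C)/C=C/C=C(\C)CO)=C\c1coc(C)n1
F14 | step 20 | C11-OTOM 7,9-dihydroxy dienal | CC(/C=C/C=C(\C)[C@H](OCO[Si](C(C)C)(C(C)C)C(C)C)[C@@H](C)[C@@H](O)C[C@@H](O)[C@@H](C)/C=C/C=C(\C)C=O)=C\c1coc(C)n1
F15 | step 20 | C11-OTOM 7,9-dihydroxy acid | CC(/C=C/C=C(\C)[C@H](OCO[Si](C(C)C)(C(C)C)C(C)C)[C@@H](C)[C@@H](O)C[C@@H](O)[C@@H](C)/C=C/C=C(\C)C(=O)O)=C\c1coc(C)n1
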